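**Retrosynthetic overview**
1. Target ⇐ global O-debenzylation of its 7,2',3'-tribenzyl ether; 4'-OMe ⇐ O-methylation; 5'-(1,1-dimethylallyl) ⇐ aromatic Claisen rearrangement of a 4'-O-prenyl ether (C3' is blocked, so the shift ends at C5').
2. 4'-Hydroxyisoflavone ⇐ 2'-hydroxychalcone by Tl(III) oxidative 1,2-aryl shift, then acid ring closure (the 4'-O-MOM group falls off in the same pot).
3. Chalcone ⇐ Claisen–Schmidt aldol condensation of 4-benzyloxy-2-hydroxyacetophenone with 2,3-bis(benzyloxy)-4-(methoxymethoxy)benzaldehyde; this is the key C–C bond joining the A- and B-ring fragments.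
4. The two fragments ⇐ 2,4-dihydroxyacetophenone and 2,3,4-trihydroxybenzaldehyde by selective O-alkylations.
5. Ring order: both benzene rings are bought; the γ-pyranone ring is the only ring formed (acid cyclisation after the aryl shift).

Assumption: the target has no stereocentre and is achiral, so there is no enantiomer to select; the only stereo-element on the way is the E geometry of chalcone 7, and the sp3 centres of 6, 8 and 13 are racemic and are destroyed again.

**Route**

Step 1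
Reactants: 1 2,4-dihydroxyacetophenone
Product: 2 1-[4-(benzyloxy)-2-hydroxyphenyl]ethan-1-one
Conditions: BnBr (1.05 equiv), K2CO3 (1.2 equiv), acetone, reflux, 6 h
Reagents that add atoms: benzyl bromide, BrCc1ccccc1
Why: Williamson etherification is selective for the 4-OH because the 2-OH is tied up in a hydrogen bond to the ketone and is far less nucleophilic.

Step 2
Reactants: 3 2,3,4-trihydroxybenzaldehyde
Product: 4 2,3-dihydroxy-4-(methoxymethoxy)benzaldehyde
Conditions: MOMCl (1.05 equiv), iPr2NEt (1.1 equiv), THF, 0 °C to rt, N2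
Reagents that add atoms: chloromethyl methyl ether, COCCl
Why: Selective O-alkylation works because the 4-OH (para to CHO) is the most acidic, the 2-OH is chelated to the aldehyde and the 3-OH is the least acidic, so one equivalent of a weak base forms and alkylates only the 4-phenoxide.

Step 3
Reactants: 4 2,3-dihydroxy-4-(methoxymethoxy)benzaldehyde
Product: 5 2,3-bis(benzyloxy)-4-(methoxymethoxy)benzaldehyde
Conditions: BnBr (2.5 equiv), K2CO3 (3 equiv), DMF, 60 °C, N2
Reagents that add atoms: benzyl bromide, BrCc1ccccc1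
Why: Exhaustive Williamson benzylation in DMF at 60 °C also alkylates the chelated 2-OH, and the MOM ether is inert to base.

Step 4
Reactants: 2 1-[4-(benzyloxy)-2-hydroxyphenyl]ethan-1-one; 5 2,3-bis(benzyloxy)-4-(methoxymethoxy)benzaldehyde
Product: 7 (E)-1-[4-(benzyloxy)-2-hydroxyphenyl]-3-[2,3-bis(benzyloxy)-4-(methoxymethoxy)phenyl]prop-2-en-1-one, via β-hydroxy ketone 6 (not isolated)
Conditions: 50% aq. KOH (10 equiv), EtOH, rt, 48 h; then AcOH to pH 6 at 0 °C
Reagents that add atoms: none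
Why: Claisen–Schmidt aldol condensation of the methyl ketone enolate with the non-enolisable aldehyde, followed by E1cB dehydration, gives the conjugated E-chalcone as the thermodynamic product; benzyl and MOM ethers are base-stable.

Step 5
Reactants: 7 (E)-1-[4-(benzyloxy)-2-hydroxyphenyl]-3-[2,3-bis(benzyloxy)-4-(methoxymethoxy)phenyl]prop-2-en-1-one
Product: 8 1-[4-(benzyloxy)-2-hydroxyphenyl]-2-[2,3-bis(benzyloxy)-4-(methoxymethoxy)phenyl]-3,3-dimethoxypropan-1-one (racemic, used crude)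
Conditions: Tl(NO3)3·3H2O (1.1 equiv), MeOH/CH(OMe)3/CH2Cl2, 0 °C to rt, 2 h; filter TlNO3, aq. NaHCO3
Reagents that add atoms: methanol, CO
Why: Thallium(III) oxidative rearrangement of a chalcone (oxythallation, then 1,2-shift of the electron-rich trialkoxyaryl group with loss of Tl(I)) gives the 1,2-diaryl-3,3-dimethoxypropanone; no other alkene is present at this stage and the new sp3 centre is racemic and is lost in step 6.

Step 6
Reactants: 8 1-[4-(benzyloxy)-2-hydroxyphenyl]-2-[2,3-bis(benzyloxy)-4-(methoxymethoxy)phenyl]-3,3-dimethoxypropan-1-one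
Product: 10 7-(benzyloxy)-3-[2,3-bis(benzyloxy)-4-hydroxyphenyl]-4H-chromen-4-one, via 4'-O-MOM isoflavone 9 (not isolated)
Conditions: 10% aq. HCl, MeOH/THF, reflux, 3 h
Reagents that add atoms: none
Why: Acid-catalysed transacetalisation by the A-ring 2-OH and loss of methanol closes the pyranone, then the MOM acetal is methanolysed; the acid-stable 2'-O-benzyl group prevents the competing closure to a 3-aroylbenzofuran and leaves 4'-OH as the only free phenol.

Step 7
Reactants: 10 7-(benzyloxy)-3-[2,3-bis(benzyloxy)-4-hydroxyphenyl]-4H-chromen-4-one; 11 prenyl bromide (1-bromo-3-methylbut-2-ene)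
Product: 12 7-(benzyloxy)-3-{2,3-bis(benzyloxy)-4-[(3-methylbut-2-en-1-yl)oxy]phenyl}-4H-chromen-4-one
Conditions: K2CO3 (2 equiv), acetone, reflux, 6 h
Reagents that add atoms: none
Why: Williamson O-alkylation of the single free phenol with a reactive allylic bromide is clean, and the isoflavone tolerates K2CO3 in acetone.

Step 8
Reactants: 12 7-(benzyloxy)-3-{2,3-bis(benzyloxy)-4-[(3-methylbut-2-en-1-yl)oxy]phenyl}-4H-chromen-4-one
Product: 14 7-(benzyloxy)-3-[2,3-bis(benzyloxy)-4-hydroxy-5-(2-methylbut-3-en-2-yl)phenyl]-4H-chromen-4-one, via ortho-dienone 13 (not isolated)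
Conditions: degassed PhNEt2, 195 °C, sealed tube, Ar, 2–3 h (stop at full conversion)
Reagents that add atoms: none
Why: Aromatic Claisen [3,3] rearrangement delivers the allyl unit with inversion to C5', the only ortho position that can re-aromatise (C3' carries OBn, para C1' is substituted), giving the 1,1-dimethylallyl phenol; the basic solvent suppresses acid-catalysed follow-up reactions and no stereocentre remains.

Step 9
Reactants: 14 7-(benzyloxy)-3-[2,3-bis(benzyloxy)-4-hydroxy-5-(2-methylbut-3-en-2-yl)phenyl]-4H-chromen-4-one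
Product: 15 7-(benzyloxy)-3-[2,3-bis(benzyloxy)-4-methoxy-5-(2-methylbut-3-en-2-yl)phenyl]-4H-chromen-4-one
Conditions: MeI (3 equiv), K2CO3 (3 equiv), DMF, 40 °C, 12 h
Reagents that add atoms: iodomethane, CI
Why: Williamson O-methylation with the small electrophile MeI in DMF works even on this doubly ortho-flanked phenol, and nothing else in the molecule is alkylated.

Step 10
Reactants: 15 7-(benzyloxy)-3-[2,3-bis(benzyloxy)-4-methoxy-5-(2-methylbut-3-en-2-yl)phenyl]-4H-chromen-4-one
Product: 16 3-[2,3-dihydroxy-4-methoxy-5-(2-methylbut-3-en-2-yl)phenyl]-7-hydroxy-4H-chromen-4-one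
Conditions: BCl3 (1 M in CH2Cl2, 6 equiv), pentamethylbenzene (9 equiv), CH2Cl2, −78 °C, 1 h; then CHCl3/MeOH at −78 °C, aqueous work-up
Reagents that add atoms: none
Why: Lewis-acid cleavage of aryl benzyl ethers with a non-Lewis-basic cation scavenger removes all three benzyl groups at −78 °C, a temperature at which the monosubstituted alkene and the aryl methyl ether are not attacked.

**Compound list**
1 | 2,4-dihydroxyacetophenone | CC(=O)c1ccc(O)cc1O | starting material
2 | 1-[4-(benzyloxy)-2-hydroxyphenyl]ethan-1-one | CC(=O)c1ccc(OCc2ccccc2)cc1O | intermediate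
3 | 2,3,4-trihydroxybenzaldehyde | O=Cc1ccc(O)c(O)c1O | starting material
4 | 2,3-dihydroxy-4-(methoxymethoxy)benzaldehyde | O=Cc1ccc(OCOC)c(O)c1O | intermediate
5 | 2,3-bis(benzyloxy)-4-(methoxymethoxy)benzaldehyde | O=Cc1ccc(OCOC)c(OCc2ccccc2)c1OCc1ccccc1 | intermediate
6 | 1-[4-(benzyloxy)-2-hydroxyphenyl]-3-[2,3-bis(benzyloxy)-4-(methoxymethoxy)phenyl]-3-hydroxypropan-1-one (racemic) | O=C(CC(O)c1ccc(OCOC)c(OCc2ccccc2)c1OCc1ccccc1)c1ccc(OCc2ccccc2)cc1O | intermediate (not isolated)
7 | (E)-1-[4-(benzyloxy)-2-hydroxyphenyl]-3-[2,3-bis(benzyloxy)-4-(methoxymethoxy)phenyl]prop-2-en-1-one | O=C(/C=C/c1ccc(OCOC)c(OCc2ccccc2)c1OCc1ccccc1)c1ccc(OCc2ccccc2)cc1O | intermediate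
8 | 1-[4-(benzyloxy)-2-hydroxyphenyl]-2-[2,3-bis(benzyloxy)-4-(methoxymethoxy)phenyl]-3,3-dimethoxypropan-1-one (racemic) | COC(OC)C(C(=O)c1ccc(OCc2ccccc2)cc1O)c1ccc(OCOC)c(OCc2ccccc2)c1OCc1ccccc1 | intermediate
9 | 7-(benzyloxy)-3-[2,3-bis(benzyloxy)-4-(methoxymethoxy)phenyl]-4H-chromen-4-one | COCOc1ccc(-c2coc3cc(OCc4ccccc4)ccc3c2=O)c(OCc2ccccc2)c1OCc1ccccc1 | intermediate (not isolated)
10 | 7-(benzyloxy)-3-[2,3-bis(benzyloxy)-4-hydroxyphenyl]-4H-chromen-4-one | Oc1ccc(-c2coc3cc(OCc4ccccc4)ccc3c2=O)c(OCc2ccccc2)c1OCc1ccccc1 | intermediate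
11 | prenyl bromide (1-bromo-3-methylbut-2-ene) | CC(C)=CCBr | starting material
12 | 7-(benzyloxy)-3-{2,3-bis(benzyloxy)-4-[(3-methylbut-2-en-1-yl)oxy]phenyl}-4H-chromen-4-one | CC(C)=CCOc1ccc(-c2coc3cc(OCc4ccccc4)ccc3c2=O)c(OCc2ccccc2)c1OCc1ccccc1 | intermediate
13 | 2,3-bis(benzyloxy)-4-[7-(benzyloxy)-4-oxo-4H-chromen-3-yl]-6-(2-methylbut-3-en-2-yl)cyclohexa-2,4-dien-1-one (racemic) | C=CC(C)(C)C1C=C(-c2coc3cc(OCc4ccccc4)ccc3c2=O)C(OCc2ccccc2)=C(OCc2ccccc2)C1=O | intermediate (not isolated)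
14 | 7-(benzyloxy)-3-[2,3-bis(benzyloxy)-4-hydroxy-5-(2-methylbut-3-en-2-yl)phenyl]-4H-chromen-4-one | C=CC(C)(C)c1cc(-c2coc3cc(OCc4ccccc4)ccc3c2=O)c(OCc2ccccc2)c(OCc2ccccc2)c1O | intermediate
15 | 7-(benzyloxy)-3-[2,3-bis(benzyloxy)-4-methoxy-5-(2-methylbut-3-en-2-yl)phenyl]-4H-chromen-4-one | C=CC(C)(C)c1cc(-c2coc3cc(OCc4ccccc4)ccc3c2=O)c(OCc2ccccc2)c(OCc2ccccc2)c1OC | intermediate
16 | 3-[2,3-dihydroxy-4-methoxy-5-(2-methylbut-3-en-2-yl)phenyl]-7-hydroxy-4H-chromen-4-one | C=CC(C)(C)c1cc(-c2coc3cc(O)ccc3c2=O)c(O)c(O)c1OC | target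

**Summary**
Total step count: 10. Longest linear sequence: 9 steps (3 to 16, steps 2–10).

**Steps most likely to fail, with fallbacks**

Step 5 (Tl(III) aryl shift; risks are premature MOM loss with over-oxidation of the B ring, and aurone formation). The fallback sets out from 7 and comes back at 10, and replaces the oxidative aryl shift by an acyl shift of the chalcone epoxide. The chelated 2'-OH of 7 is capped (NaH, MOMCl, DMF, 0 °C) to give the 2'-O-MOM chalcone F1. Weitz–Scheffer epoxidation (30% H2O2, NaOH, MeOH/THF, 0 °C) gives the racemic trans-epoxy ketone F2. BF3·OEt2 (CH2Cl2, −20 °C) opens the epoxide at the benzylic carbon and the aroyl group migrates, giving the α-formyl deoxybenzoin F3. 10% HCl in MeOH at reflux then removes both MOM groups and cyclodehydrates to 10; partial MOM loss in the BF3 step does no harm.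

Step 8 (thermal Claisen; risks are abnormal Claisen, cyclisation or loss of the prenyl group at 195 °C). The fallback sets out from 10 and comes back at 15, and introduces the side chain by cross-coupling instead of a sigmatropic shift. NBS (1.0 equiv, MeCN, 0 °C) brominates the only free position ortho to the 4'-OH and gives 7-(benzyloxy)-3-[2,3-bis(benzyloxy)-5-bromo-4-hydroxyphenyl]-4H-chromen-4-one F4. MeI/K2CO3/DMF gives the bromo methyl ether F5. A Pd-catalysed γ-selective (SE2') Suzuki–Miyaura coupling with prenylboronic acid pinacol ester (Pd(OAc)2, bulky biarylphosphine, aq. K3PO4, THF, 40–60 °C) then installs the 1,1-dimethylallyl group and gives 15.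

Step 10 (BCl3 debenzylation; risks are attack on the vinyl group or loss of the 4'-OMe). The fallback sets out from 10 and comes back at 16, and removes the benzyl groups before any alkene is present. 10 is taken to the bromo methyl ether F5 (via F4) as described for step 8. BCl3/pentamethylbenzene (CH2Cl2, −78 °C) on F5 gives the bromo triol F6. MOMCl/iPr2NEt (CH2Cl2) gives the tris-MOM ether F7. The same γ-selective coupling with prenylboronic acid pinacol ester gives the tris-MOM ether of the target F8. 2 M HCl in MeOH at 40 °C then gives 16; the vinyl group cannot cyclise because its ortho neighbour is the methyl ether.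

**Further compounds**
F1 | step 5 | (E)-1-[4-(benzyloxy)-2-(methoxymethoxy)phenyl]-3-[2,3-bis(benzyloxy)-4-(methoxymethoxy)phenyl]prop-2-en-1-one | O=C(/C=C/c1ccc(OCOC)c(OCc2ccccc2)c1OCc1ccccc1)c1ccc(OCc2ccccc2)cc1OCOC
F2 | step 5 | [4-(benzyloxy)-2-(methoxymethoxy)phenyl]{trans-3-[2,3-bis(benzyloxy)-4-(methoxymethoxy)phenyl]oxiran-2-yl}methanone (racemic, one enantiomer drawn) | O=C([C@@H]1O[C@H]1c1ccc(OCOC)c(OCc2ccccc2)c1OCc1ccccc1)c1ccc(OCc2ccccc2)cc1OCOC
F3 | step 5 | 3-[4-(benzyloxy)-2-(methoxymethoxy)phenyl]-2-[2,3-bis(benzyloxy)-4-(methoxymethoxy)phenyl]-3-oxopropanal (racemic) | O=CC(C(=O)c1ccc(OCc2ccccc2)cc1OCOC)c1ccc(OCOC)c(OCc2ccccc2)c1OCc1ccccc1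
F4 | step 8 | 7-(benzyloxy)-3-[2,3-bis(benzyloxy)-5-bromo-4-hydroxyphenyl]-4H-chromen-4-one | Oc1c(Br)cc(-c2coc3cc(OCc4ccccc4)ccc3c2=O)c(OCc2ccccc2)c1OCc1ccccc1
F5 | step 8 | 7-(benzyloxy)-3-[2,3-bis(benzyloxy)-5-bromo-4-methoxyphenyl]-4H-chromen-4-one | COc1c(Br)cc(-c2coc3cc(OCc4ccccc4)ccc3c2=O)c(OCc2ccccc2)c1OCc1ccccc1
F6 | step 10 | 3-(5-bromo-2,3-dihydroxy-4-methoxyphenyl)-7-hydroxy-4H-chromen-4-one | COc1c(Br)cc(-c2coc3cc(O)ccc3c2=O)c(O)c1O
F7 | step 10 | 3-[5-bromo-4-methoxy-2,3-bis(methoxymethoxy)phenyl]-7-(methoxymethoxy)-4H-chromen-4-one | COc1c(Br)cc(-c2coc3cc(OCOC)ccc3c2=O)c(OCOC)c1OCOC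
F8 | step 10 | 3-[4-methoxy-2,3-bis(methoxymethoxy)-5-(2-methylbut-3-en-2-yl)phenyl]-7-(methoxymethoxy)-4H-chromen-4-one | C=CC(C)(C)c1cc(-c2coc3cc(OCOC)ccc3c2=O)c(OCOC)c(OCOC)c1OC
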